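**Strategy.** The tetramethyl-dione ring is disconnected at its enol-ether carbons. The ring segment C(CH3)2–C(=O)–C(CH3)2–C(=O) is exactly the four-membered ring of cheap 2,2,4,4-tetramethylcyclobutane-1,3-dione. The two remaining ring carbons (the O-bearing sp2 carbon and its neighbour that carries the side chain) are an acetate unit. In the key step the acetate enolate adds to the cyclobutanedione, the strained ring opens by retro-Claisen cleavage and re-closes by Dieckmann condensation: a one-flask two-carbon ring expansion to syncarpic acid. A domino Knoevenagel/hetero-Diels–Alder reaction with isovaleraldehyde and (−)-β-caryophyllene then builds the dihydropyran ring and the three new stereocentres.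

Key step: step 1

Assumption: commercial (−)-β-caryophyllene (1R,9S) supplies the absolute configuration. Compound 5 is drawn as the triketone although it is largely enolised, and 3 and 4 are drawn neutral although they are present as lithium alkoxide and enolate.

**Step 1**
Reactants: 1 2,2,4,4-tetramethylcyclobutane-1,3-dione; 2 ethyl acetate
Product: 5 syncarpic acid, via cyclobutanol aldolate 3 (not isolated), via diketo ester enolate 4 (not isolated)
Conditions: LDA (commercial solution, 1.05 equiv), 2, THF, −78 °C; add 1, −78 °C → rt; then KOtBu (1.5 equiv), THF, rt → 60 °C; aq. HCl work-up
Reagents that add atoms: none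
Why: Proposed new method: the lithium enolate of 2 adds to one of the two equivalent, strain-activated carbonyls of 1 to give aldolate 3; on warming the alkoxide cleaves a ring C(O)–C(CH3)2 bond by retro-Claisen fragmentation, driven by release of cyclobutane strain, to give acyclic diketo ester 4 as its enolate; KOtBu then equilibrates to the isopropyl-ketone enolate, which attacks the ester carbonyl and expels ethoxide (Dieckmann condensation, 6-exo-trig closure of the six-membered ring). The closest known reaction types are the nucleophile-triggered ring opening of 1 by alkoxides, amines and organometallic reagents, ring enlargement of cyclic β-dicarbonyl compounds by addition–fragmentation, and the alkoxide cyclisation of a 2,2,4-trimethyl-3-oxopentanoyl malonate to the same ring. No stereocentre is formed. The step needs fragmentation to win over simple retro-aldol, which is secured because retro-aldol only returns the reactants while strain-releasing ring opening is irreversible; which ring bond breaks is irrelevant because 1 is symmetric and both cleavages give the same chain. It also needs C- over O-acylation in the closure, which is secured thermodynamically: an enol lactone from O-attack is reopened by alkoxide and the doubly stabilised enolate of 5 is the sink. Addition is completed at −78 °C before warming so that alkoxide released later does not meet unreacted 1.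

**Step 2**
Reactants: 5 syncarpic acid; 6 3-methylbutanal (isovaleraldehyde); 7 (−)-β-caryophyllene
Product: 9 tomentodione A, via alkylidene trione 8 (not isolated)
Conditions: 6 (1.5 equiv), 7 (3 equiv), EDDA (20 mol %), toluene, 80 °C, sealed tube; chromatography
Reagents that add atoms: none
Why: Domino Knoevenagel/inverse-electron-demand hetero-Diels–Alder reaction (Tietze type): EDDA condenses 5 with 6 to the alkylidene trione 8, whose 1-oxadiene adds suprafacially to the strained E-trisubstituted C4=C5 alkene of 7 (not the exocyclic methylene) with oxygen bonding to the methyl-bearing carbon, so that the trans C4/C5 relationship comes from the E geometry, the absolute sense (4R,5S) from attack on the exposed outer face of the major ring conformers (the face known from epoxidation of 7), and C1′ (S) from the orientation of the oxadiene that places the isobutyl group cis to H-5; the other orientation gives the C1′ epimer, the expected co-product, which should be removed by chromatography.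

**Compound list**
1 | 2,2,4,4-tetramethylcyclobutane-1,3-dione | CC1(C)C(=O)C(C)(C)C1=O | starting material
2 | ethyl acetate | CCOC(C)=O | starting material
3 | ethyl 2-(1-hydroxy-2,2,4,4-tetramethyl-3-oxocyclobutyl)acetate (formed as its lithium alkoxide) | CCOC(=O)CC1(O)C(C)(C)C(=O)C1(C)C | intermediate
4 | ethyl 4,4,6-trimethyl-3,5-dioxoheptanoate (formed as its enolate) | CCOC(=O)CC(=O)C(C)(C)C(=O)C(C)C | intermediate
5 | syncarpic acid (2,2,4,4-tetramethylcyclohexane-1,3,5-trione) | CC1(C)C(=O)CC(=O)C(C)(C)C1=O | intermediate
6 | 3-methylbutanal (isovaleraldehyde) | CC(C)CC=O | starting material
7 | (−)-β-caryophyllene, (1R,4E,9S)-4,11,11-trimethyl-8-methylidenebicyclo[7.2.0]undec-4-ene | C/C1=C\CCC(=C)[C@H]2CC(C)(C)[C@@H]2CC1 | starting material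
8 | 2,2,4,4-tetramethyl-6-(3-methylbutylidene)cyclohexane-1,3,5-trione | CC(C)CC=C1C(=O)C(C)(C)C(=O)C(C)(C)C1=O | intermediate
9 | tomentodione A: (1R,9S)-caryophyllane core whose C4–C5 bond is fused to a dihydropyran ring, O on C4 (R, bearing CH3), CH(isobutyl) carbon C1′ (S) on C5 (S), isobutyl cis to H-5 and trans to the C4 methyl; the pyran C=C is the enol-ether double bond of the 2,2,4,4-tetramethylcyclohexane-1,3-dione ring; exocyclic methylene retained | C=C1CC[C@H]2[C@H](CC(C)C)C3=C(O[C@]2(C)CC[C@@H]2[C@@H]1CC2(C)C)C(C)(C)C(=O)C(C)(C)C3=O | target

**Total step count:** 2
**Longest linear sequence:** 2 steps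

**Steps most likely to fail** (the route has only two steps, so both are ranked)

1. Step 1 (Proposed new method). Addition to the hindered carbonyl may be slow enough for the ester enolate to self-condense. The ring-opened β-keto ester enolate may also stall before the Dieckmann closure, or alkoxide may cleave its non-enolisable 1,3-diketone unit instead of cyclising it. The fallback uses known chemistry, sets out from 1 and returns at 5. It keeps the same atom mapping (the four ring carbons of 1 plus two carbons of a C2 donor) but gives up the one-operation ring expansion and spreads ring opening and re-closure over separate precedented operations. Compound 1 is isomerised with catalytic AlCl3 (neat, warm) to the β-lactone dimer 3,3-dimethyl-4-(propan-2-ylidene)oxetan-2-one F1. F1 C-acylates sodium dimethyl malonate (NaH, THF) to dimethyl 2-(2,2,4-trimethyl-3-oxopentanoyl)propanedioate F2. NaOMe in MeOH at reflux closes the ring by Dieckmann condensation to methyl 3,3,5,5-tetramethyl-2,4,6-trioxocyclohexane-1-carboxylate F3. Aqueous NaOH, then HCl with heating, hydrolyses and decarboxylates F3 to 5.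

2. Step 2. The heterodiene may be consumed by Michael addition of a second molecule of 5, or by tautomerisation to a dienol, before the hindered alkene reacts. The orientation of the oxadiene over the alkene may be poorly controlled, which lowers the share of the desired C1′ configuration. The fallback sets out from 5 and returns at 9. Compound 5 is condensed with 6 and thiophenol (cat. piperidine, EtOH, rt; Knoevenagel/thia-Michael trapping) to the isolable sulfide 2,2,4,4-tetramethyl-6-[3-methyl-1-(phenylsulfanyl)butyl]cyclohexane-1,3,5-trione F4, which is purified. F4 is then heated with excess 7 in toluene at 110 °C, where retro-thia-Michael loss of thiophenol releases 8 in low stationary concentration for the hetero-Diels–Alder reaction to 9. This fallback addresses loss of the heterodiene, not the C1′ selectivity.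

**Further compounds**
F1 | step 1 | 3,3-dimethyl-4-(propan-2-ylidene)oxetan-2-one | CC(C)=C1OC(=O)C1(C)C
F2 | step 1 | dimethyl 2-(2,2,4-trimethyl-3-oxopentanoyl)propanedioate | COC(=O)C(C(=O)OC)C(=O)C(C)(C)C(=O)C(C)C
F3 | step 1 | methyl 3,3,5,5-tetramethyl-2,4,6-trioxocyclohexane-1-carboxylate | COC(=O)C1C(=O)C(C)(C)C(=O)C(C)(C)C1=O
F4 | step 2 | 2,2,4,4-tetramethyl-6-[3-methyl-1-(phenylsulfanyl)butyl]cyclohexane-1,3,5-trione | CC(C)CC(Sc1ccccc1)C1C(=O)C(C)(C)C(=O)C(C)(C)C1=O
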